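The numbers in the tables stem from a simulated flask with made-up constants, noise included.

Take the amounts first: 12 mM of starting material with 24.0 mM of reagent, the same in grey, teal, red and ochre, while the vessel, the dosing and the time differ, with teal keeping its mixture 400 min on average against 80 min in the other three.

| flask | starting material | reagent | remark | time |
|---|---|---|---|---|
| eta | 12 mM | 24 mM | run made earlier |  |
| zeta | 17 mM | 24 mM | run made earlier |  |
| epsilon | 26 mM | 24 mM | run made earlier |  |
| beta | 12 mM | 12 mM | run made earlier |  |
| grey | 12 mM | 24.0 mM | one stirred flow tank at steady state, fed with the mixture as stated, mean residence time 80 min |  |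
| teal | 12 mM | 24.0 mM | a single well-mixed tank run continuously and read at steady state, 400 min in it on average |  |
| red | 12 mM | 24.0 mM | a closed flask charged with all of it at once and left for 80 min | 80 min |
| ochre | 12 mM | 24.0 mM (fed, over 80.0 min) | a stirred flask in which reagent is dosed at a steady rate over 80.0 min without added volume, worked up at 80 min | 80 min |

| run | time / min | target / % | side product / % | starting material / % |
|---|---|---|---|---|
| eta | 6.00 | 1 | 1 | 93 |
| eta | 15.0 | 0 | 6 | 80 |
| eta | 20.0 | 0 | 12 | 75 |
| eta | 30.0 | 5 | 21 | 66 |
| eta | 40.0 | 4 | 27 | 60 |
| eta | 50.0 | 6 | 35 | 47 |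
| zeta | 15.0 | 0 | 12 | 81 |
| zeta | 30.0 | 3 | 25 | 65 |
| zeta | 40.0 | 2 | 31 | 55 |
| zeta | 60.0 | 5 | 44 | 43 |
| zeta | 80.0 | 8 | 54 | 35 |
| zeta | 90.0 | 4 | 57 | 28 |
| epsilon | 15.0 | 5 | 13 | 80 |
| epsilon | 30.0 | 0 | 30 | 64 |
| epsilon | 40.0 | 1 | 34 | 55 |
| epsilon | 60.0 | 1 | 50 | 40 |
| epsilon | 80.0 | 5 | 56 | 32 |
| epsilon | 90.0 | 4 | 62 | 30 |
| beta | 20.0 | 0 | 8 | 88 |
| beta | 40.0 | 3 | 19 | 72 |
| beta | 60.0 | 1 | 27 | 63 |
| beta | 80.0 | 2 | 39 | 56 |
| beta | 90.0 | 1 | 39 | 51 |

(each reading ± 1.5 percentage points)

- in percentages every species weighs as the starting material in it: one side product counts as two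
- the stated concentrations are those of everything mixed, before any reaction; amounts are the same in each set-up
- the feed brings no volume worth counting
- the earlier runs were made in a closed, stirred flask

- the set-up with the highest share of target in all that became target or side product, at the outlet or at the end ("none" if the first two lie within 2 percentage points) (grey / teal / red / ochre / none)
- share of target in all that became target or side product, at the outlet or at the end, grey
- share of target in all that became target or side product, at the outlet or at the end, teal
- share of target in all that became target or side product, at the outlet or at the end, red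
- share of target in all that became target or side product, at the outlet or at the end, ochre

Over the last two readings of the zeta run, target against side product, both in percent, stands at 0.108, and from the start of that run to those readings [reagent]/[starting material] climbs from 1.41 to about 3.39, if one reagent goes per two starting material lost. Divide by the mean of these, 2.40, and keep 0.0450 as g, the selectivity factor: percent of target formed per percent of side product formed, per unit of [reagent]/[starting material].

A steady tank makes its product at outlet concentrations, so take the share there as gx/(1+gx), with x the outlet ratio. For teal, set reagent at 18.0 mM and scale the loss in the eta run to teal's residence time and that reagent level: this gives a tank number of 4.53, so starting material leaves at 2.17 mM. Then x is 8.30, higher than the 2.00 at which red starts, and my share for teal is 27.2%.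

The forecast gives 13.5% for grey, 21% for teal, 14% for red and 7.5% for ochre, calling ochre “reagent starved early”. It picks teal, and my teal figure is higher than its own.

    reagent + intermediate A → intermediate B (k = 0.410 M⁻¹ min⁻¹)
    intermediate B → intermediate C (k = 0.00420 min⁻¹)
    intermediate B → target (k = 0.320 min⁻¹)
    starting material + intermediate A → side product (k = 4.00 M⁻¹ min⁻¹)
    starting material + reagent ⇌ intermediate A (K = 68.0 M⁻¹, k = 0.480 M⁻¹ min⁻¹)
    intermediate C ⇌ intermediate D (K = 1.80, k = 0.0360 min⁻¹)

Teal gives 23.0%, ahead of grey at 13.6%, red at 12.5% and ochre at 6.78%. Teal's outlet holds 22.3% of the starting material, and g on that amount gives 24.5%. Grey's outlet holds 50.2%, and g on that gives 13.6%, where the flask gives 13.6%.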